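**Retrosynthetic overview**
1. The target is (13S,14R)-labd-8(17)-ene-13,14,15-triol with acetate on O15 and propanoate on O14. The two esters are disconnected first: primary O15 is acetylated, then secondary O14 is propionylated, and tertiary O13 stays free.
2. The anti 13,14-diol comes from (E)-copalol by Sharpless epoxidation to the (13S,14S)-epoxy alcohol and Payne rearrangement/hydroxide opening, which inverts C14 only.
3. (E)-Copalol comes from a C13=C14 Horner–Wadsworth–Emmons disconnection (C18 methyl ketone plus triethyl phosphonoacetate), followed by ester reduction.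
4. The methyl ketone comes from permanganate degradation of (+)-manool. No ring is formed in the route: rings A and B, with C5, C9, C10 and the 8(17)-methylene, are taken intact from manool.

Assumption: commercial (+)-manool is (13R)-labda-8(17),14-dien-13-ol with the 5S,9S,10S decalin of the target; labdane numbering is used throughout.

**Route**

Step 1
Reactants: 1 (+)-manool, (13R)-labda-8(17),14-dien-13-ol
Product: 3 14,15-dinorlabd-8(17)-en-13-one, via hydroxy acid 2 (not isolated)
Conditions: KMnO4 (4 equiv, in portions), acetone/H2O, 0 °C → rt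
Reagents that add atoms: none
Why: Permanganate oxidative cleavage of the unhindered vinyl carbinol gives hydroxy acid 2, which is decarboxylated oxidatively to the methyl ketone (its oxygen is the original O13), while the 8(17)-methylene flanked by C9 and the C10 methyl reacts much more slowly; the C13 centre is deliberately erased and C5, C9, C10 are untouched.

Step 2
Reactants: 3 14,15-dinorlabd-8(17)-en-13-one; 4 triethyl phosphonoacetate
Product: 5 ethyl (13E)-labda-8(17),13-dien-15-oate
Conditions: NaH, THF, 0 °C → reflux; SiO2 chromatography (removes the minor 13Z ester)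
Reagents that add atoms: triethyl phosphonoacetate (4), CCOC(=O)CP(=O)(OCC)OCC
Why: Horner–Wadsworth–Emmons olefination of the unhindered methyl ketone, in which reversible adduct formation places the ester trans to the larger CH2 branch (about 5:1 E:Z expected), so the 13E geometry needed for the later stereochemistry is obtained after chromatography.

Step 3
Reactants: 5 ethyl (13E)-labda-8(17),13-dien-15-oate
Product: 6 (13E)-labda-8(17),13-dien-15-ol (copalol, normal series)
Conditions: iBu2AlH (2.5 equiv), CH2Cl2, −78 → 0 °C; aq. potassium sodium tartrate work-up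
Reagents that add atoms: none
Why: 1,2-Reduction of the conjugated ester by the aluminium hydride gives the allylic alcohol without touching either alkene or the E geometry.

Step 4
Reactants: 6 (13E)-labda-8(17),13-dien-15-ol
Product: 7 (13S,14S)-13,14-epoxylabd-8(17)-en-15-ol
Conditions: Ti(OiPr)4 (10 mol %), (+)-diethyl (2R,3R)-tartrate (12 mol %), t-BuOOH (2 equiv), 4 Å molecular sieves, CH2Cl2, −20 °C
Reagents that add atoms: tert-butyl hydroperoxide, CC(C)(C)OO
Why: Katsuki–Sharpless asymmetric epoxidation, in which the titanium tartrate complex binds the allylic alcohol so only the 13,14-alkene reacts, and the (2R,3R)-tartrate sets both C13 and C14 as S in the same sense in which geraniol gives (2S,3S)-2,3-epoxygeraniol (reagent control, the ring stereocentres being remote).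

Step 5
Reactants: 7 (13S,14S)-13,14-epoxylabd-8(17)-en-15-ol
Product: 9 (13S,14R)-labd-8(17)-ene-13,14,15-triol, via terminal epoxide 8 (not isolated)
Conditions: aq. NaOH (0.5 mol/L), t-BuOH, 75 °C
Reagents that add atoms: water, O (reacting as hydroxide supplied by NaOH, [Na+].[OH-])
Why: Payne rearrangement, in which the C15 alkoxide opens the epoxide at C14 with inversion (the C13–O bond is untouched, so 13S is kept) to give terminal epoxide 8, which hydroxide then opens at the unhindered primary C15 (Curtin–Hammett), leaving C14 as R.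

Step 6
Reactants: 9 (13S,14R)-labd-8(17)-ene-13,14,15-triol
Product: 10 (13S,14R)-15-acetoxylabd-8(17)-ene-13,14-diol
Conditions: AcCl (1.1 equiv), 2,4,6-collidine, CH2Cl2, −78 °C
Reagents that add atoms: acetyl chloride, CC(=O)Cl
Why: Kinetically selective acylation of the primary hydroxyl at low temperature with a hindered pyridine base, the secondary O14 next to a fully substituted carbon and the tertiary O13 being too hindered to compete; no stereocentre is touched.

Step 7
Reactants: 10 (13S,14R)-15-acetoxylabd-8(17)-ene-13,14-diol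
Product: 11 (13S,14R)-15-acetoxy-13-hydroxylabd-8(17)-en-14-yl propanoate (target CNP0275533.1)
Conditions: (EtCO)2O (1.5 equiv), 4-(dimethylamino)pyridine (10 mol %), pyridine, 0 °C → rt
Reagents that add atoms: propionic anhydride, CCC(=O)OC(=O)CC
Why: Nucleophilic-catalysed (Steglich-type) esterification of the only remaining secondary alcohol, with the tertiary 13-OH inert under these mild conditions and the configuration at C14 retained because only the O–H bond reacts.

**Compound list**
1 | (+)-manool, (13R)-labda-8(17),14-dien-13-ol | C=C1CC[C@H]2C(C)(C)CCC[C@]2(C)[C@H]1CC[C@@](C)(O)C=C | starting material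
2 | hydroxy acid, (13R)-13-hydroxy-15-norlabd-8(17)-en-14-oic acid | C=C1CC[C@H]2C(C)(C)CCC[C@]2(C)[C@H]1CC[C@@](C)(O)C(=O)O | intermediate
3 | 14,15-dinorlabd-8(17)-en-13-one | C=C1CC[C@H]2C(C)(C)CCC[C@]2(C)[C@H]1CCC(C)=O | intermediate
4 | triethyl phosphonoacetate | CCOC(=O)CP(=O)(OCC)OCC | starting material
5 | ethyl (13E)-labda-8(17),13-dien-15-oate | C=C1CC[C@H]2C(C)(C)CCC[C@]2(C)[C@H]1CC/C(C)=C/C(=O)OCC | intermediate
6 | (13E)-labda-8(17),13-dien-15-ol (copalol) | C=C1CC[C@H]2C(C)(C)CCC[C@]2(C)[C@H]1CC/C(C)=C/CO | intermediate
7 | (13S,14S)-13,14-epoxylabd-8(17)-en-15-ol | C=C1CC[C@H]2C(C)(C)CCC[C@]2(C)[C@H]1CC[C@]3(C)O[C@H]3CO | intermediate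
8 | terminal epoxide, (13S,14R)-14,15-epoxylabd-8(17)-en-13-ol | C=C1CC[C@H]2C(C)(C)CCC[C@]2(C)[C@H]1CC[C@](C)(O)[C@H]3CO3 | intermediate
9 | (13S,14R)-labd-8(17)-ene-13,14,15-triol | C=C1CC[C@H]2C(C)(C)CCC[C@]2(C)[C@H]1CC[C@](C)(O)[C@@H](CO)O | intermediate
10 | (13S,14R)-15-acetoxylabd-8(17)-ene-13,14-diol | C=C1CC[C@H]2C(C)(C)CCC[C@]2(C)[C@H]1CC[C@](C)(O)[C@@H](COC(C)=O)O | intermediate
11 | (13S,14R)-15-acetoxy-13-hydroxylabd-8(17)-en-14-yl propanoate | C=C1CC[C@H]2C(C)(C)CCC[C@]2(C)[C@H]1CC[C@](C)(O)[C@@H](COC(C)=O)OC(=O)CC | target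

**Totals**
Total step count: 7. Longest linear sequence: 7 steps (1 → 11).

**Steps most likely to fail, and fallbacks**

Step 1. Permanganate may also attack the 8(17)-methylene or over-oxidise, lowering the yield of 3. The fallback sets out from 1 and comes back to the route at 6, avoiding permanganate and the olefination altogether. Manool 1 undergoes Babler–Dauben oxidative 1,3-transposition with pyridinium chlorochromate, (C5H5NH)[CrO3Cl], in CH2Cl2 at rt to give (13E)-labda-8(17),13-dien-15-al F1 as the major geometric isomer. Luche reduction (NaBH4, CeCl3·7H2O, MeOH, 0 °C) and chromatography on AgNO3-impregnated SiO2 to remove the 13Z alcohol then deliver 6. The price is a poorer E:Z ratio (roughly 2:1), which is why it is not the main route.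

Step 2. The E:Z ratio of the olefination of a methyl ketone is only moderate and the ester isomers may be hard to separate. The fallback sets out from 3 and comes back at 5, building the trisubstituted alkene stereospecifically. Kinetic enolisation of 3 on the methyl side (LiN(iPr)2, THF, −78 °C) and trapping with ClP(O)(OEt)2 gives diethyl 4-[(1S,4aS,8aS)-5,5,8a-trimethyl-2-methylidenedecahydronaphthalen-1-yl]but-1-en-2-yl phosphate F2. Elimination with more LiN(iPr)2 (−78 °C → rt) gives 4-[(1S,4aS,8aS)-5,5,8a-trimethyl-2-methylidenedecahydronaphthalen-1-yl]but-1-yne F3. Negishi carboalumination (Me3Al, Cp2ZrCl2, CH2Cl2, rt) adds methyl and aluminium syn across the alkyne to give dimethyl[(1E)-2-methyl-4-[(1S,4aS,8aS)-5,5,8a-trimethyl-2-methylidenedecahydronaphthalen-1-yl]but-1-en-1-yl]alane F4. F4 is acylated in the same flask with ClCO2Et to give 5 as a single 13E isomer; the 1,1-disubstituted ring alkene does not carbometalate.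

Step 5. The Payne rearrangement/hydroxide opening can be slow for this lipophilic, fully substituted epoxide and may stall or give oligomeric ethers. The fallback sets out from 6 and comes back at 9, using the opposite epoxide and the opposite regiochemistry of opening. Sharpless epoxidation of 6 with (−)-diethyl (2S,3S)-tartrate (Ti(OiPr)4, t-BuOOH, 4 Å molecular sieves, CH2Cl2, −20 °C) gives (13R,14R)-13,14-epoxylabd-8(17)-en-15-ol F5. Acid-catalysed hydrolysis (HClO4 cat., THF/H2O, 0 °C) then opens the epoxide at the tertiary C13 with inversion while C14 keeps its oxygen, giving the same (13S,14R)-triol 9. The risk moved to this variant is acid-induced participation of the 8(17)-alkene, hence dilute acid and low temperature.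

**Further compounds**
F1 | step 1 | (13E)-labda-8(17),13-dien-15-al | C=C1CC[C@H]2C(C)(C)CCC[C@]2(C)[C@H]1CC/C(C)=C/C=O
F2 | step 2 | diethyl 4-[(1S,4aS,8aS)-5,5,8a-trimethyl-2-methylidenedecahydronaphthalen-1-yl]but-1-en-2-yl phosphate | C=C1CC[C@H]2C(C)(C)CCC[C@]2(C)[C@H]1CCC(=C)OP(=O)(OCC)OCC
F3 | step 2 | 4-[(1S,4aS,8aS)-5,5,8a-trimethyl-2-methylidenedecahydronaphthalen-1-yl]but-1-yne | C=C1CC[C@H]2C(C)(C)CCC[C@]2(C)[C@H]1CCC#C
F4 | step 2 | dimethyl[(1E)-2-methyl-4-[(1S,4aS,8aS)-5,5,8a-trimethyl-2-methylidenedecahydronaphthalen-1-yl]but-1-en-1-yl]alane | C=C1CC[C@H]2C(C)(C)CCC[C@]2(C)[C@H]1CC/C(C)=C/[Al](C)C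
F5 | step 5 | (13R,14R)-13,14-epoxylabd-8(17)-en-15-ol | C=C1CC[C@H]2C(C)(C)CCC[C@]2(C)[C@H]1CC[C@@]3(C)O[C@@H]3CO
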